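The runs are simulated for an exercise.

Take the ratio of the last two target readings of the ash run and set it against the ratio of their times: this shows how steeply target grows with time late in the run. Carry the result to the bench as a time.

| setting | ash | Wednesday's | Tuesday's | Friday's | Thursday's | Sunday's |
|---|---|---|---|---|---|---|
| starting material | 0.37 M | 0.74 M | 0.74 M | 0.74 M | 0.74 M | 0.74 M |
| reagent | 3 equiv (fed, over 1.2 min) | 3.00 equiv (fed, over 1.2 min) | 3.00 equiv (fed, over 2.5 min) | 3.00 equiv (fed, over 5.0 min) | 3.00 equiv (fed, over 10 min) | 3.00 equiv (fed, over 20 min) |
| remark | run made earlier |  |  |  |  |  |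
| time |  | 1.5 h | 1.5 h | 1.5 h | 1.5 h | 1.5 h |

ash run (percent of the starting material charged)

| time / min | target / % | starting material / % |
|---|---|---|
| 8.00 | 0 | 89.5 |
| 15.0 | 0 | 81.7 |
| 25.0 | 1.5 | 70.9 |
| 50.0 | 2.9 | 55.5 |
| 90.0 | 6.4 | 41.7 |

(readings scatter by 0.5 percentage points)

- a reading or a percentage of target counts all its forms, free or not
- "hardly changes" means that all values lie within two and a half points (for a concentration: within two and a half percent of the largest)
- a reading of starting material is of its free form alone

- amount of target at the end, in percent of the starting material charged for Wednesday's, Tuesday's, Friday's, Thursday's, Sunday's, in this order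
- the course of these numbers from the first flask to the last (rises all the way / falls all the way / falls, then rises / rises, then falls / hardly changes)

You are taking over flasks that differ in their feed time. Wednesday's flask holds c(starting material) = 0.74 M and, once fed, c(reagent) = 2.22 M, twice the ash run's values. Expect a slow flask: at 90.0 min, the ash run shows starting material 41.7 % and target 6.4 %, so 51.9 % stands in neither reading. Do not expect target to follow the loss of starting material.

Reckon the cost of a slower feed this way. A steady feed puts reagent in, on average, half its feed time late, so compare flasks by that delay. Read the growth exponent, then divide the asked time by it: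

n = ln(6.4 % / 2.9 %) / ln(90.0 min / 50.0 min) = 1.35

T = 90 min / n = 66.8 min

Call T the delay scale: if target grows as time to the power n, the share of final target lost to a small extra delay is that delay divided by T. Treat T as a rough reading: the scatter of 0.5 percentage points sits on small target readings, and those readings come from the ash run at 0.37 M, not from these flasks.

Sunday's flask is delayed 9.40 min beyond Wednesday's, which costs 14.1 % of its target. On the forecast's first value, that is 1.4 points. So I reckon that the course hardly changes, and you need not hurry a feed.

The forecast gives 9.6 %, 9.5 %, 9.3 %, 8.9 % and 8.1 %, and calls the course "hardly changes", reasoning that “Slow feeding only delays binding by about half the feed time”. Its drop is 1.5 points, larger than mine.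

The flasks end at 10.2 %, 10.1 %, 9.96 %, 9.59 % and 8.88 %; the course: hardly changes.

    starting material + reagent → intermediate A (k = 0.00445 M⁻¹ min⁻¹)
    starting material + reagent ⇌ intermediate B (K = 0.917 M⁻¹, k = 0.00844 M⁻¹ min⁻¹)
    starting material + reagent ⇌ intermediate C (K = 0.517 M⁻¹, k = 0.00107 M⁻¹ min⁻¹)
    intermediate A → target (k = 0.00671 min⁻¹)
    crystals ⇌ target, rate k5*(cs5 - [target]) while solid is left; crystals form when [target] > cs5 (solubility = 0.250 M, k = 1.41 min⁻¹)

Sunday's flask ends 12.9 % below Wednesday's, against the 14.1 % reckoned from T. Sunday's flask held starting material 75.6 % at the end of its feed, after 0.333 h, and 24.4 % after 1.50 h, where Wednesday's flask held 22.7 %. Now use T on Thursday's flask: its extra delay of 4.40 min costs 6.58 %, which takes Wednesday's 10.2 % down to 9.53 %, and Thursday's flask stands at 9.59 %.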